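## Structural features

The target is a sesquineolignan. Its core is a cis-fused 2,6-diaryl-3,7-dioxabicyclo[3.3.0]octane (furofuran, atoms C1, C2, O3, C4, C5, C6, O7, C8). C6 carries ring A (4-hydroxy-3,5-dimethoxyphenyl). C2 carries ring B, which is also the benzo ring of a 2,3-dihydrobenzofuran (ring C, atoms O1′, C2′, C3′) bearing ring D (4-hydroxy-3-methoxyphenyl) on C2′ and a hydroxymethyl group on C3′.

The furofuran holds four contiguous stereocentres, C2–C1–C5–C6, configured (1R,2S,5R,6S) with both aryl groups on the convex face. Ring C holds two adjacent ones, (2′S,3′S), with aryl and hydroxymethyl cis, the less stable arrangement. The flat ring B separates the two arrays, so neither can direct the other and each needs its own source of absolute configuration.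

The fragile points are the three benzylic C–O bonds para to oxygen substituents (C2–O3, C6–O7, O1′–C2′). They ionise in acid and, once the phenols are free, can open through p-quinone methides in base. The cis ring C drifts to trans whenever C2′ or C3′ becomes labile, and the benzylic ethers exclude hydrogenolysis.

The real difficulty is threefold: fixing C1 and C5 absolutely, joining three different oxygenated aryl units in a defined order, and closing the cis ring C last under non-equilibrating conditions.

The key step uses the fact that C1 and C5 each carry one aryl carbinol carbon (C2, C6) and one oxygenated methylene (C8, C4). That is the pattern left when an aroyl anion equivalent and an aryl aldehyde are added across the C=C bond of a 5-alkoxybutenolide, whose carbonyl and acetal carbons become C8 and C4.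

## Logic of the disconnections

**24 to 23 to 22.** Only the two aryl O–Si bonds are cut last, because the free phenols are the most labile form of the molecule. The C3′ hydroxymethyl group is then traced to a methyl ester. The gain is that every earlier step handles non-ionisable aryl ethers, and the ester is the acceptor group a carbenoid needs. The demands are buffered fluoride (no phenoxide) and an ester reduction that does not touch the acidic C3′–H.

**22 to 21.** The C2′–C3′ bond is cut as a carbenoid insertion into a benzylic ether C–H bond. Ring C and both of its stereocentres disappear, leaving a benzyl aryl ether with a diazoacetate side arm. The catalyst must impose the cis geometry and the absolute sense on a substrate whose other stereocentres are remote.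

**21 to 20 to 17 + 19.** The aryl–C(N2) bond is cut back to an aryl iodide and the O–CH2 bond of the benzyl ether back to a phenol and a benzylic alcohol. Ring D becomes a two-step vanillin derivative and ring B a 2-iodophenol. The coupling must keep the diazo group, and the etherification must work at a doubly ortho-substituted phenol without endangering aryl silyl ethers.

**17 to 16 to 15.** The C–I bond and then the O-allyl bond are cut. Iodine goes to the only open position ortho to a free phenol, and allyl is the one ring B protecting group orthogonal to the silyl ether on ring A. The iodination must prefer the phenol ring over two other electron-rich rings.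

**15 to 14.** C2–O3 and C6–O7 are cut. Both are benzylic C–O bonds that can form through cations, so the configuration of the two carbinol carbons in 14 does not matter. The bicycle opens to a chain with only C1 and C5 defined. Closure must place both aryl groups exo and must not be left to equilibrate.

**14 to 13 to 12.** The four C–OH carbons of 14 are returned to a ketone (C6), a lactone carbonyl (C8) and an acetal carbon (C4), and the ketone to a dithiane. This reveals a butyrolactone carrying a chiral acetal and an acyl anion equivalent. The dithiane must be hydrolysed beside an allyl ether and a free alcohol, and one hydride reagent must reduce three carbons and release the auxiliary.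

**12 to 4 + 7 + 9.** C5–C6 and C1–C2 are cut in one operation. Three components of similar size result, and C1 and C5 are set from a single acetal stereocentre. The step needs 1,4-addition, anti delivery twice, and trapping of the enolate before it equilibrates.

**Starting materials.** 4 goes back to 2 and 3, and 2 to 1. 7 goes back to 6 and then 5. 9 goes back to 8. 19 goes back to 18 and then 8. Each is a one- or two-step functional-group change on a commodity chemical.

## Other disconnections considered

**Alternative 1:** The cut is the same pair of bonds as in step 9 (C2–O3, C6–O7), but at the hydrocarbon oxidation level.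
- **Forward step:** the (2R,3R)-dibenzylbutanediol A2 would be dehydrogenated twice with DDQ. Each 4-hydroxybenzyl group would pass through a p-quinone methide captured by the hydroxymethyl group on the far bridgehead, giving (+)-medioresinol A1.
- **In favour:** A2 has only two stereocentres, which the same butenolide chemistry could set with a benzyl halide as the enolate trap. No carbinol epimers arise, no dithiane must be hydrolysed, and closure is a near-neutral conjugate addition expected to place the aryl groups exo.
- **Against here:** the step needs both phenols free, so it ends in A1 with a ring A and a ring B hydroxyl that must then be told apart for the O-benzylation. A quinone methide next to a second electron-rich arene can also be captured by carbon (aryltetralin formation). A1 still has two oxidisable 4-hydroxybenzylic C–H bonds.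
- **Comparison:** both plans reach the same bicycle. The alternative is the better one in needing no stereoconvergence by ionising alcohols, and it would be about two steps shorter to the furofuran. The chosen plan is preferred because it keeps the two phenols differentiated from first step to last and avoids a stoichiometric oxidant on a substrate with three electron-rich rings.

**Alternative 2:** The cut is O1′–C2′ of ring C.
- **Forward step:** the syn-configured phenol A4, its two stereocentres set by an Evans aldol reaction, would close by intramolecular Mitsunobu etherification (PPh3, diisopropyl azodicarboxylate). The phenol displaces the activated benzylic hydroxyl with inversion to give the cis-dihydrobenzofuran A3.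
- **In favour:** relative and absolute configuration come from a very reliable auxiliary-controlled reaction and are transferred stereospecifically. No diazo compound or rhodium catalyst is needed, and the tosylate on ring D suppresses an SN1 leak. On predictability of the C2′/C3′ stereochemistry this is the equal of the carbenoid insertion of step 16, and probably better.
- **Against here:** A3 has no substituent at C5′ of ring B. The whole furofuran would therefore have to be grown on a molecule that already contains the sensitive cis ring C, starting with a regioselective arene functionalisation. The acid closure of step 9 would then run beside a second ionisable benzylic ether. Final tosylate removal needs base just as a p-hydroxyphenyl group is freed next to that ether.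
- **Comparison:** attaching and removing the auxiliary, protecting the primary alcohol and detosylating add about four operations relative to steps 14 to 17. The chosen order (robust furofuran first, fragile cis ring last) is judged safer.

**Alternative 3:** C2 is disconnected on both sides (O3–C2 and C1–C2).
- **Forward step:** the 2-aryl-3-(hydroxymethyl)-2,3-dihydrofuran A6 and the dimethyl acetal A7 of aldehyde 9 would react under TMSOTf. The hydroxyl of A6 exchanges into the acetal, the enol ether carbon C1 attacks the aryl-stabilised oxocarbenium ion (Prins-type closure), and methanol captures the new cation at C8 to give the bicyclic acetal A5.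
- **In favour:** one C–C bond, one C–O bond and the second ring form in a single convergent step from two fragments of similar size, with no hydride or mercury reagent. In convergence and atom economy of the ring-forming step it is the better plan.
- **Against here:** A6 must be made as a single enantiomer with the C5/C6 trans relationship, which moves the stereochemical work into a separate synthesis of an acid-sensitive enol ether. The configuration at C2 depends on the oxocarbenium geometry in the closing transition state, and an endo aryl group is a realistic outcome. The C8 methoxy group must afterwards be removed by ionic reduction (silane and Lewis acid), which can also ionise C2–O3 and C6–O7.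
- **Comparison:** after that reduction the chemistry used from 15 onwards would apply unchanged, so the two plans are equal downstream. The chosen plan spends three hydrolysis, reduction and closure steps (7 to 9) but draws both bridgehead centres from an inexpensive crystalline auxiliary in one step. The alternative has the shorter ring assembly but the longer and less certain route to its chiral fragment.

Key step: step 6

**Remarks on the chemistry**

(a) Consistency check: the (5R) acetal carbon and l-menthyl group of 4, the 3,4-trans/4,5-trans arrangement of 12 and the (1R,5R) bridgeheads of 24 were compared centre by centre and agree. The dihydrobenzofuran of 24 is cis, (2′S,3′S).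

(b) Design changes to the precursors. Both phenol oxygens that must last to the end are carried as triisopropylsilyl ethers, not tert-butyldimethylsilyl ethers, because aryl tert-butyldimethylsilyl ethers are at risk from LiAlH4, phenoxides and amines; one buffered fluoride step removes both. The ring B allyl ether needs its own removal (step 10) before the free phenol can direct the iodination. The dithiane is opened with HgCl2/CaCO3, a weak electrophile, because of the allyl ether and the free benzylic alcohol.

(c) Assumption: the benzylic carbinol carbons made in steps 6 and 8 are each expected as a pair of epimers. 12 and 13 are drawn with the aldol carbinol in the configuration that maps onto C2, and 14 leaves the carbinol from step 8 undefined. Both centres are reset in step 9.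

(d) The exo placement of both aryl groups in step 9 is treated as the outcome of ring closure onto the benzylic cations. It is preserved by short exposure to acid, since re-ionisation can reach the C2 and C6 epimers.

## Route

Step 1
Reactants: 1 furfural
Product: 2 5-hydroxyfuran-2(5H)-one (racemic hemiacetal)
Conditions: O2, visible light, rose bengal (C20H2Cl4I4Na2O5, cat.), MeOH, rt
Reagents that add atoms: oxygen, O=O
Why: Dye-sensitised photo-oxygenation: singlet oxygen adds across the furan in a [4+2] cycloaddition and methanol solvolyses the endoperoxide with loss of the formyl carbon as methyl formate, leaving the hydroxybutenolide; no stereocentre is fixed because the hemiacetal carbon is labile.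

Step 2
Reactants: 2 5-hydroxyfuran-2(5H)-one; 3 l-menthol, (1R,2S,5R)-2-isopropyl-5-methylcyclohexan-1-ol
Product: 4 (5R)-5-(l-menthyloxy)furan-2(5H)-one
Conditions: (1S)-(+)-10-camphorsulfonic acid (cat.), toluene, reflux with azeotropic removal of water; crystallisation from hexane; mother liquor re-equilibrated with the same acid
Reagents that add atoms: none
Why: Acid-catalysed acetalisation of the lactol gives both C5 epimers, which interconvert under the acid; the (5R) epimer is the crystalline one, so crystallisation with re-equilibration of the mother liquor should funnel the mixture into a single diastereomer.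

Step 3
Reactants: 5 syringaldehyde (4-hydroxy-3,5-dimethoxybenzaldehyde)
Product: 6 3,5-dimethoxy-4-(triisopropylsilyloxy)benzaldehyde
Conditions: TIPSCl, imidazole, DMF, rt → 40 °C
Reagents that add atoms: triisopropylsilyl chloride, CC(C)[Si](Cl)(C(C)C)C(C)C
Why: Silylation of an acidic, hindered phenol; the triisopropylsilyl ether should withstand the organolithium, hydride, weak acid and amine conditions ahead and fall only to fluoride in step 18.

Step 4
Reactants: 6 3,5-dimethoxy-4-(triisopropylsilyloxy)benzaldehyde
Product: 7 2-[3,5-dimethoxy-4-(triisopropylsilyloxy)phenyl]-1,3-dithiane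
Conditions: HS(CH2)3SH, BF3·OEt2 (cat.), CH2Cl2, 0 °C
Reagents that add atoms: propane-1,3-dithiol, SCCCS
Why: Lewis-acid-catalysed dithioacetalisation turns the formyl carbon into an acyl anion equivalent (umpolung); the aryl silyl ether should tolerate catalytic BF3·OEt2 at 0 °C.

Step 5
Reactants: 8 vanillin (4-hydroxy-3-methoxybenzaldehyde)
Product: 9 4-allyloxy-3-methoxybenzaldehyde
Conditions: allyl bromide, K2CO3, acetone, reflux
Reagents that add atoms: allyl bromide, C=CCBr
Why: Williamson ether synthesis on the phenoxide; the allyl ether is inert to enolates, hydride and acid and can later be removed selectively beside the silyl ether.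

Step 6
Reactants: 7 2-[3,5-dimethoxy-4-(triisopropylsilyloxy)phenyl]-1,3-dithiane; 4 (5R)-5-(l-menthyloxy)furan-2(5H)-one; 9 4-allyloxy-3-methoxybenzaldehyde
Product: 12 (3S,4R,5R)-3-[(S)-(4-allyloxy-3-methoxyphenyl)(hydroxy)methyl]-4-{2-[3,5-dimethoxy-4-(triisopropylsilyloxy)phenyl]-1,3-dithian-2-yl}-5-(l-menthyloxy)dihydrofuran-2(3H)-one, via 2-lithio-1,3-dithiane 10 (not isolated), via lithium enolate 11 (not isolated)
Conditions: n-BuLi, THF, −78 → −20 °C; 4, THF, −78 °C; 9, THF, −78 °C; AcOH, −78 °C
Reagents that add atoms: none
Why: n-BuLi deprotonates 7 to the sulfur-stabilised benzylic anion 10, which adds 1,4 to the unsaturated lactone 4 (Michael addition, C5–C6 bond), and the lithium enolate 11 is trapped by aldehyde 9 in an aldol addition (C1–C2 bond); the closest known reaction type is the tandem conjugate addition–enolate trapping of lithiated 2-aryl-1,3-dithianes on 5-alkoxybutenolides, established for dibenzylbutyrolactone and furofuran lignans. No ring is closed. The β-carbon (later C5) is controlled by the menthyloxy group on the acetal carbon, which shields one face of the flat butenolide so that the bulky anion enters anti to it (4,5-trans). The α-carbon (later C1) is controlled by relay: the new quaternary dithianyl substituent blocks its own face of 11, so the aldehyde is bound on the opposite face (3,4-trans). The carbinol carbon (later C2) depends only on the aldol transition state of a lactone enolate of fixed geometry, so both epimers are to be expected, which is harmless because that centre is ionised in step 9. The step needs 1,4- over 1,2-addition, secured by the soft, hindered, delocalised anion meeting a doubly activated alkene in THF without additives. It also needs aldol trapping to outrun proton transfer and retro-Michael or retro-aldol reversal, secured by a non-enolisable aldehyde added at −78 °C and a cold acidic quench.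

Step 7
Reactants: 12 (3S,4R,5R)-3-[(S)-(4-allyloxy-3-methoxyphenyl)(hydroxy)methyl]-4-{2-[3,5-dimethoxy-4-(triisopropylsilyloxy)phenyl]-1,3-dithian-2-yl}-5-(l-menthyloxy)dihydrofuran-2(3H)-one
Product: 13 (3S,4R,5R)-3-[(S)-(4-allyloxy-3-methoxyphenyl)(hydroxy)methyl]-4-[3,5-dimethoxy-4-(triisopropylsilyloxy)benzoyl]-5-(l-menthyloxy)dihydrofuran-2(3H)-one
Conditions: HgCl2, CaCO3, MeCN–H2O (4:1), rt → 50 °C; product used without delay
Reagents that add atoms: water, O
Why: Thiophilic, mercury-assisted hydrolysis of the dithioacetal unmasks the aryl ketone; HgCl2 buffered with CaCO3 is a weak electrophile toward alkenes and the medium stays neutral, so the allyl ether, the lactone acetal and the β-hydroxy group should be left alone, and the trans,trans lactone is the stable arrangement at both enolisable carbons.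

Step 8
Reactants: 13 (3S,4R,5R)-3-[(S)-(4-allyloxy-3-methoxyphenyl)(hydroxy)methyl]-4-[3,5-dimethoxy-4-(triisopropylsilyloxy)benzoyl]-5-(l-menthyloxy)dihydrofuran-2(3H)-one
Product: 14 (1S,2R,3R)-1-(4-allyloxy-3-methoxyphenyl)-4-[3,5-dimethoxy-4-(triisopropylsilyloxy)phenyl]-2,3-bis(hydroxymethyl)butane-1,4-diol (epimers at C4)
Conditions: LiAlH4, THF, 0 °C → rt; aqueous NaOH work-up
Reagents that add atoms: none
Why: Hydride reduces the ketone and the lactone; the lactol alkoxide collapses with loss of menthoxide and the freed aldehyde is reduced too, so C8 and C4 both arrive as hydroxymethyl groups. The new carbinol carbon (C6) forms without control, which is acceptable because it is ionised in step 9.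

Step 9
Reactants: 14 (1S,2R,3R)-1-(4-allyloxy-3-methoxyphenyl)-4-[3,5-dimethoxy-4-(triisopropylsilyloxy)phenyl]-2,3-bis(hydroxymethyl)butane-1,4-diol
Product: 15 (1R,2S,5R,6S)-2-(4-allyloxy-3-methoxyphenyl)-6-[3,5-dimethoxy-4-(triisopropylsilyloxy)phenyl]-3,7-dioxabicyclo[3.3.0]octane
Conditions: p-toluenesulfonic acid monohydrate (10 mol %), 4 Å molecular sieves, CH2Cl2, 0 °C → rt; quenched with Et3N at full conversion
Reagents that add atoms: none
Why: Acid-catalysed double cyclodehydration (SN1 etherification): each electron-rich benzylic alcohol ionises to a cation stabilised by its para oxygen and is captured by the hydroxymethyl group on the remote bridgehead in a 5-exo closure. The cis-fused bicycle should steer each aryl group to the convex, exo side at C2 and C6 whatever the carbinol configuration was, so the epimers converge; the acid is neutralised promptly because the benzylic ethers can re-ionise.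

Step 10
Reactants: 15 (1R,2S,5R,6S)-2-(4-allyloxy-3-methoxyphenyl)-6-[3,5-dimethoxy-4-(triisopropylsilyloxy)phenyl]-3,7-dioxabicyclo[3.3.0]octane
Product: 16 4-{(1R,2S,5R,6S)-6-[3,5-dimethoxy-4-(triisopropylsilyloxy)phenyl]-3,7-dioxabicyclo[3.3.0]octan-2-yl}-2-methoxyphenol
Conditions: Pd(PPh3)4 (cat.), morpholine, THF, rt
Reagents that add atoms: none
Why: Tsuji–Trost deallylation: the aryl allyl ether ionises to a π-allyl palladium complex and the allyl group is passed to morpholine; the near-neutral conditions should leave the silyl ether and the benzylic ethers untouched.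

Step 11
Reactants: 16 4-{(1R,2S,5R,6S)-6-[3,5-dimethoxy-4-(triisopropylsilyloxy)phenyl]-3,7-dioxabicyclo[3.3.0]octan-2-yl}-2-methoxyphenol
Product: 17 4-{(1R,2S,5R,6S)-6-[3,5-dimethoxy-4-(triisopropylsilyloxy)phenyl]-3,7-dioxabicyclo[3.3.0]octan-2-yl}-2-iodo-6-methoxyphenol
Conditions: I2, NaHCO3, THF–H2O, 0 °C → rt
Reagents that add atoms: iodine, II
Why: Electrophilic iodination of a phenol under weakly basic conditions; only one position ortho to the hydroxyl is open and the para position is blocked, and unactivated I2 should not attack the two non-phenolic rings.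

Step 12
Reactants: 8 vanillin
Product: 18 3-methoxy-4-(triisopropylsilyloxy)benzaldehyde
Conditions: TIPSCl, imidazole, DMF, rt
Reagents that add atoms: triisopropylsilyl chloride, CC(C)[Si](Cl)(C(C)C)C(C)C
Why: Standard phenol silylation; the same silyl group as on ring A is used so that one fluoride step frees both phenols at the end.

Step 13
Reactants: 18 3-methoxy-4-(triisopropylsilyloxy)benzaldehyde
Product: 19 [3-methoxy-4-(triisopropylsilyloxy)phenyl]methanol
Conditions: NaBH4, MeOH, 0 °C
Reagents that add atoms: none
Why: Borohydride reduction of the aldehyde to the primary benzylic alcohol; the aryl triisopropylsilyl ether is stable to these conditions.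

Step 14
Reactants: 17 4-{(1R,2S,5R,6S)-6-[3,5-dimethoxy-4-(triisopropylsilyloxy)phenyl]-3,7-dioxabicyclo[3.3.0]octan-2-yl}-2-iodo-6-methoxyphenol; 19 [3-methoxy-4-(triisopropylsilyloxy)phenyl]methanol
Product: 20 (1R,2S,5R,6S)-2-(3-iodo-5-methoxy-4-{[3-methoxy-4-(triisopropylsilyloxy)phenyl]methoxy}phenyl)-6-[3,5-dimethoxy-4-(triisopropylsilyloxy)phenyl]-3,7-dioxabicyclo[3.3.0]octane
Conditions: PPh3, diisopropyl azodicarboxylate, THF, 0 °C → rt
Reagents that add atoms: none
Why: Mitsunobu etherification: the alkoxyphosphonium ion of the primary benzylic alcohol is displaced by the acidic 2-iodo-6-methoxyphenol; no base or halide is present, so both aryl silyl ethers are safe.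

Step 15
Reactants: 20 (1R,2S,5R,6S)-2-(3-iodo-5-methoxy-4-{[3-methoxy-4-(triisopropylsilyloxy)phenyl]methoxy}phenyl)-6-[3,5-dimethoxy-4-(triisopropylsilyloxy)phenyl]-3,7-dioxabicyclo[3.3.0]octane
Product: 21 methyl 2-diazo-2-(5-{(1R,2S,5R,6S)-6-[3,5-dimethoxy-4-(triisopropylsilyloxy)phenyl]-3,7-dioxabicyclo[3.3.0]octan-2-yl}-3-methoxy-2-{[3-methoxy-4-(triisopropylsilyloxy)phenyl]methoxy}phenyl)acetate
Conditions: methyl diazoacetate, Pd(PPh3)4 (10 mol %), Ag2CO3, Et3N, toluene, rt
Reagents that add atoms: methyl diazoacetate, COC(=O)C=[N+]=[N-]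
Why: Palladium-catalysed cross-coupling of an aryl iodide with the C–H bond of a diazoacetate (oxidative addition, base-assisted transfer of the diazo ester to palladium, reductive elimination), which keeps the diazo group; Ag2CO3 takes up iodide and the proton, and Et3N acts as proton shuttle.

Step 16
Reactants: 21 methyl 2-diazo-2-(5-{(1R,2S,5R,6S)-6-[3,5-dimethoxy-4-(triisopropylsilyloxy)phenyl]-3,7-dioxabicyclo[3.3.0]octan-2-yl}-3-methoxy-2-{[3-methoxy-4-(triisopropylsilyloxy)phenyl]methoxy}phenyl)acetate
Product: 22 methyl (2S,3R)-7-methoxy-2-[3-methoxy-4-(triisopropylsilyloxy)phenyl]-5-{(1R,2S,5R,6S)-6-[3,5-dimethoxy-4-(triisopropylsilyloxy)phenyl]-3,7-dioxabicyclo[3.3.0]octan-2-yl}-2,3-dihydro-1-benzofuran-3-carboxylate (2,3-cis)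
Conditions: Rh2(R-PTTL)4 (dirhodium tetrakis[N-phthaloyl-(R)-tert-leucinate], 2 mol %), toluene, −60 °C
Reagents that add atoms: none
Why: Intramolecular carbenoid C–H insertion: the rhodium carbene inserts into the benzylic C–H bond alpha to the ether oxygen (1,5-insertion) and closes ring C. The phthalimido-tert-leucinate ligands select which diastereotopic hydrogen and which carbene face react, which should give the cis (2′S,3′R) ester under kinetic control at low temperature; the remote furofuran centres turn any mis-induction into a diastereomer that can be removed.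

Step 17
Reactants: 22 methyl (2S,3R)-7-methoxy-2-[3-methoxy-4-(triisopropylsilyloxy)phenyl]-5-{(1R,2S,5R,6S)-6-[3,5-dimethoxy-4-(triisopropylsilyloxy)phenyl]-3,7-dioxabicyclo[3.3.0]octan-2-yl}-2,3-dihydro-1-benzofuran-3-carboxylate
Product: 23 [(2S,3S)-7-methoxy-2-[3-methoxy-4-(triisopropylsilyloxy)phenyl]-5-{(1R,2S,5R,6S)-6-[3,5-dimethoxy-4-(triisopropylsilyloxy)phenyl]-3,7-dioxabicyclo[3.3.0]octan-2-yl}-2,3-dihydro-1-benzofuran-3-yl]methanol
Conditions: i-Bu2AlH, CH2Cl2, −78 → −20 °C; aqueous potassium sodium tartrate
Reagents that add atoms: none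
Why: Non-basic hydride reduction of the ester to the primary alcohol at low temperature, so the acidic C3′–H is not removed and the cis relationship is kept (the descriptor changes from 3′R to 3′S only through the priority change).

Step 18
Reactants: 23 [(2S,3S)-7-methoxy-2-[3-methoxy-4-(triisopropylsilyloxy)phenyl]-5-{(1R,2S,5R,6S)-6-[3,5-dimethoxy-4-(triisopropylsilyloxy)phenyl]-3,7-dioxabicyclo[3.3.0]octan-2-yl}-2,3-dihydro-1-benzofuran-3-yl]methanol
Product: 24 (1R,2S,5R,6S)-6-(4-hydroxy-3,5-dimethoxyphenyl)-2-[(2S,3S)-2-(4-hydroxy-3-methoxyphenyl)-3-(hydroxymethyl)-7-methoxy-2,3-dihydro-1-benzofuran-5-yl]-3,7-dioxabicyclo[3.3.0]octane (CNP0126146.1)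
Conditions: Bu4NF, AcOH (1:1), THF, 0 °C → rt
Reagents that add atoms: none
Why: Fluoride cleaves both aryl Si–O bonds; acetic acid protonates each phenoxide as it forms, which should prevent opening of the benzylic ethers through p-quinone methides and so protect C2′ of the cis ring from epimerisation.

## Compound list

1 | furfural | O=Cc1ccco1 | starting material
2 | 5-hydroxyfuran-2(5H)-one | O=C1C=CC(O)O1 | intermediate
3 | l-menthol | C[C@@H]1CC[C@H]([C@@H](C1)O)C(C)C | starting material
4 | (5R)-5-(l-menthyloxy)furan-2(5H)-one | O=C1C=C[C@H](O[C@@H]2C[C@H](C)CC[C@H]2C(C)C)O1 | intermediate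
5 | syringaldehyde | COc1cc(C=O)cc(OC)c1O | starting material
6 | 3,5-dimethoxy-4-(triisopropylsilyloxy)benzaldehyde | COc1cc(C=O)cc(OC)c1O[Si](C(C)C)(C(C)C)C(C)C | intermediate
7 | 2-[3,5-dimethoxy-4-(triisopropylsilyloxy)phenyl]-1,3-dithiane | COc1cc(cc(OC)c1O[Si](C(C)C)(C(C)C)C(C)C)C1SCCCS1 | intermediate
8 | vanillin | COc1cc(C=O)ccc1O | starting material
9 | 4-allyloxy-3-methoxybenzaldehyde | C=CCOc1ccc(C=O)cc1OC | intermediate
10 | 2-lithio-2-[3,5-dimethoxy-4-(triisopropylsilyloxy)phenyl]-1,3-dithiane (not isolated) | [Li]C1(SCCCS1)c1cc(OC)c(O[Si](C(C)C)(C(C)C)C(C)C)c(OC)c1 | intermediate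
11 | lithium enolate of the (4R,5R) conjugate adduct (not isolated) | [Li]OC1=C[C@@H](C2(SCCCS2)c2cc(OC)c(O[Si](C(C)C)(C(C)C)C(C)C)c(OC)c2)[C@H](O[C@@H]2C[C@H](C)CC[C@H]2C(C)C)O1 | intermediate
12 | (3S,4R,5R)-3-[(S)-(4-allyloxy-3-methoxyphenyl)(hydroxy)methyl]-4-{2-[3,5-dimethoxy-4-(triisopropylsilyloxy)phenyl]-1,3-dithian-2-yl}-5-(l-menthyloxy)dihydrofuran-2(3H)-one | C=CCOc1ccc(cc1OC)[C@@H](O)[C@H]1C(=O)O[C@@H](O[C@@H]2C[C@H](C)CC[C@H]2C(C)C)[C@@H]1C1(SCCCS1)c1cc(OC)c(O[Si](C(C)C)(C(C)C)C(C)C)c(OC)c1 | intermediate
13 | (3S,4R,5R)-3-[(S)-(4-allyloxy-3-methoxyphenyl)(hydroxy)methyl]-4-[3,5-dimethoxy-4-(triisopropylsilyloxy)benzoyl]-5-(l-menthyloxy)dihydrofuran-2(3H)-one | C=CCOc1ccc(cc1OC)[C@@H](O)[C@H]1C(=O)O[C@@H](O[C@@H]2C[C@H](C)CC[C@H]2C(C)C)[C@@H]1C(=O)c1cc(OC)c(O[Si](C(C)C)(C(C)C)C(C)C)c(OC)c1 | intermediate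
14 | (1S,2R,3R)-1-(4-allyloxy-3-methoxyphenyl)-4-[3,5-dimethoxy-4-(triisopropylsilyloxy)phenyl]-2,3-bis(hydroxymethyl)butane-1,4-diol (C4 epimers) | C=CCOc1ccc(cc1OC)[C@@H](O)[C@@H](CO)[C@H](CO)C(O)c1cc(OC)c(O[Si](C(C)C)(C(C)C)C(C)C)c(OC)c1 | intermediate
15 | (1R,2S,5R,6S)-2-(4-allyloxy-3-methoxyphenyl)-6-[3,5-dimethoxy-4-(triisopropylsilyloxy)phenyl]-3,7-dioxabicyclo[3.3.0]octane | C=CCOc1ccc(cc1OC)[C@H]1OC[C@H]2[C@@H]1CO[C@@H]2c1cc(OC)c(O[Si](C(C)C)(C(C)C)C(C)C)c(OC)c1 | intermediate
16 | 4-{(1R,2S,5R,6S)-6-[3,5-dimethoxy-4-(triisopropylsilyloxy)phenyl]-3,7-dioxabicyclo[3.3.0]octan-2-yl}-2-methoxyphenol | COc1cc(ccc1O)[C@H]1OC[C@H]2[C@@H]1CO[C@@H]2c1cc(OC)c(O[Si](C(C)C)(C(C)C)C(C)C)c(OC)c1 | intermediate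
17 | 4-{(1R,2S,5R,6S)-6-[3,5-dimethoxy-4-(triisopropylsilyloxy)phenyl]-3,7-dioxabicyclo[3.3.0]octan-2-yl}-2-iodo-6-methoxyphenol | COc1cc(cc(I)c1O)[C@H]1OC[C@H]2[C@@H]1CO[C@@H]2c1cc(OC)c(O[Si](C(C)C)(C(C)C)C(C)C)c(OC)c1 | intermediate
18 | 3-methoxy-4-(triisopropylsilyloxy)benzaldehyde | COc1cc(C=O)ccc1O[Si](C(C)C)(C(C)C)C(C)C | intermediate
19 | [3-methoxy-4-(triisopropylsilyloxy)phenyl]methanol | COc1cc(CO)ccc1O[Si](C(C)C)(C(C)C)C(C)C | intermediate
20 | (1R,2S,5R,6S)-2-(3-iodo-5-methoxy-4-{[3-methoxy-4-(triisopropylsilyloxy)phenyl]methoxy}phenyl)-6-[3,5-dimethoxy-4-(triisopropylsilyloxy)phenyl]-3,7-dioxabicyclo[3.3.0]octane | COc1cc(cc(I)c1OCc1ccc(O[Si](C(C)C)(C(C)C)C(C)C)c(OC)c1)[C@H]1OC[C@H]2[C@@H]1CO[C@@H]2c1cc(OC)c(O[Si](C(C)C)(C(C)C)C(C)C)c(OC)c1 | intermediate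
21 | methyl 2-diazo-2-(5-{(1R,2S,5R,6S)-6-[3,5-dimethoxy-4-(triisopropylsilyloxy)phenyl]-3,7-dioxabicyclo[3.3.0]octan-2-yl}-3-methoxy-2-{[3-methoxy-4-(triisopropylsilyloxy)phenyl]methoxy}phenyl)acetate | COc1cc(cc(C(=[N+]=[N-])C(=O)OC)c1OCc1ccc(O[Si](C(C)C)(C(C)C)C(C)C)c(OC)c1)[C@H]1OC[C@H]2[C@@H]1CO[C@@H]2c1cc(OC)c(O[Si](C(C)C)(C(C)C)C(C)C)c(OC)c1 | intermediate
22 | methyl (2S,3R)-7-methoxy-2-[3-methoxy-4-(triisopropylsilyloxy)phenyl]-5-{(1R,2S,5R,6S)-6-[3,5-dimethoxy-4-(triisopropylsilyloxy)phenyl]-3,7-dioxabicyclo[3.3.0]octan-2-yl}-2,3-dihydro-1-benzofuran-3-carboxylate | COc1cc([C@H]2Oc3c(OC)cc([C@H]4OC[C@H]5[C@@H]4CO[C@@H]5c4cc(OC)c(O[Si](C(C)C)(C(C)C)C(C)C)c(OC)c4)cc3[C@H]2C(=O)OC)ccc1O[Si](C(C)C)(C(C)C)C(C)C | intermediate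
23 | [(2S,3S)-7-methoxy-2-[3-methoxy-4-(triisopropylsilyloxy)phenyl]-5-{(1R,2S,5R,6S)-6-[3,5-dimethoxy-4-(triisopropylsilyloxy)phenyl]-3,7-dioxabicyclo[3.3.0]octan-2-yl}-2,3-dihydro-1-benzofuran-3-yl]methanol | COc1cc([C@H]2Oc3c(OC)cc([C@H]4OC[C@H]5[C@@H]4CO[C@@H]5c4cc(OC)c(O[Si](C(C)C)(C(C)C)C(C)C)c(OC)c4)cc3[C@H]2CO)ccc1O[Si](C(C)C)(C(C)C)C(C)C | intermediate
24 | (1R,2S,5R,6S)-6-(4-hydroxy-3,5-dimethoxyphenyl)-2-[(2S,3S)-2-(4-hydroxy-3-methoxyphenyl)-3-(hydroxymethyl)-7-methoxy-2,3-dihydro-1-benzofuran-5-yl]-3,7-dioxabicyclo[3.3.0]octane | COc1cc([C@H]2Oc3c(OC)cc([C@H]4OC[C@H]5[C@@H]4CO[C@@H]5c4cc(OC)c(O)c(OC)c4)cc3[C@H]2CO)ccc1O | target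

## Step count and least certain steps

Total: 18 steps. Longest linear sequence: 13 steps (3, 4, 6 to 11, 14 to 18; the branch through steps 1 and 2 is of equal length).

**Step 6 (key step).** Most likely failures are 1,2-addition of 10 to the lactone carbonyl, proton transfer to enolate 11 before the aldehyde is captured, and retro-Michael or retro-aldol reversal on warming. All follow from the reversibility of both bond formations and the basicity of the intermediates. Fallback, from 7 and 4, returning at 12: the conjugate addition is run alone and quenched cold to give the isolable adduct (4R,5R)-4-{2-[3,5-dimethoxy-4-(triisopropylsilyloxy)phenyl]-1,3-dithian-2-yl}-5-(l-menthyloxy)dihydrofuran-2(3H)-one F1. F1 is then re-enolised with LiN(i-Pr)2 at −78 °C, if needed transmetalated with ZnCl2, and treated with 9 in a separate aldol step, so the two bond formations are decoupled and optimised one at a time.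

**Step 9.** The ring A carbinol may ionise sluggishly, because its para oxygen is silylated and twisted out of conjugation by two flanking methoxy groups. Forcing the acid would then re-ionise the already closed ring B side (loss of exo control at C2), invite Friedel–Crafts capture of a cation by the other arene, or strip the silyl group. Fallback, from 14, returning at 15: the silyl ether is removed first (Bu4NF, AcOH, THF) to give (1S,2R,3R)-1-(4-allyloxy-3-methoxyphenyl)-4-(4-hydroxy-3,5-dimethoxyphenyl)-2,3-bis(hydroxymethyl)butane-1,4-diol F2. The free p-hydroxybenzylic alcohol closes through its p-quinone methide under much milder acid (pyridinium p-toluenesulfonate, CH2Cl2), under which the ring B carbinol also closes, giving 4-[(1R,2S,5R,6S)-6-(4-allyloxy-3-methoxyphenyl)-3,7-dioxabicyclo[3.3.0]octan-2-yl]-2,6-dimethoxyphenol F3. Re-silylation of F3 (TIPSCl, imidazole, DMF) leads back to 15.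

**Step 14.** O-alkylation may be slow at a phenol flanked by iodine and methoxy, while the electron-rich benzylic oxyphosphonium ion ionises and is lost to C-alkylation or self-condensation. Fallback, from 19 and 17, returning at 20: 19 is converted by an Appel reaction (CBr4, PPh3, CH2Cl2, 0 °C) into [4-(bromomethyl)-2-methoxyphenoxy]triisopropylsilane F4. F4 then alkylates the potassium phenoxide of 17 (K2CO3, acetone) in a Williamson ether synthesis; the robust triisopropylsilyl ethers keep this basic variant open.

**Step 15.** Palladium may decompose the diazo ester (carbene dimerisation, azine formation) faster than it adds oxidatively to an electron-rich, ortho-substituted aryl iodide, and nitrogen may be lost from 21 on the metal. Fallback, from 20, returning at 21: Negishi-type coupling of 20 with the Reformatsky reagent BrZnCH2CO2Me (Pd(dba)2, XPhos, THF) gives methyl 2-(5-{(1R,2S,5R,6S)-6-[3,5-dimethoxy-4-(triisopropylsilyloxy)phenyl]-3,7-dioxabicyclo[3.3.0]octan-2-yl}-3-methoxy-2-{[3-methoxy-4-(triisopropylsilyloxy)phenyl]methoxy}phenyl)acetate F5. Regitz diazo transfer (4-acetamidobenzenesulfonyl azide, DBU, MeCN) then converts F5 into 21; two known steps replace one.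

**Step 16.** The catalyst may discriminate poorly (facial selectivity and cis versus trans) because the benzyloxy group on ring B sits between two ortho substituents and is twisted. Carbene dimerisation may also compete if insertion is slow at low temperature. Fallback, from 20, returning at 23: a covalent auxiliary is added to the catalyst control. Step 15 is run with (1R,2S,5R)-menthyl diazoacetate to give the l-menthyl aryldiazoacetate F6. Insertion with the same rhodium catalyst gives the l-menthyl (2′S,3′R)-cis ester F7, in which any C2′/C3′ stereoisomers differ next to a chiral ester and should be separable by chromatography or crystallisation. Reduction of F7 with i-Bu2AlH gives 23 and releases l-menthol.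

## Further compounds

F1 | step 6 | (4R,5R)-4-{2-[3,5-dimethoxy-4-(triisopropylsilyloxy)phenyl]-1,3-dithian-2-yl}-5-(l-menthyloxy)dihydrofuran-2(3H)-one | O=C1C[C@@H](C2(SCCCS2)c2cc(OC)c(O[Si](C(C)C)(C(C)C)C(C)C)c(OC)c2)[C@H](O[C@@H]2C[C@H](C)CC[C@H]2C(C)C)O1
F2 | step 9 | (1S,2R,3R)-1-(4-allyloxy-3-methoxyphenyl)-4-(4-hydroxy-3,5-dimethoxyphenyl)-2,3-bis(hydroxymethyl)butane-1,4-diol (C4 epimers) | C=CCOc1ccc(cc1OC)[C@@H](O)[C@@H](CO)[C@H](CO)C(O)c1cc(OC)c(O)c(OC)c1
F3 | step 9 | 4-[(1R,2S,5R,6S)-6-(4-allyloxy-3-methoxyphenyl)-3,7-dioxabicyclo[3.3.0]octan-2-yl]-2,6-dimethoxyphenol | C=CCOc1ccc(cc1OC)[C@H]1OC[C@H]2[C@@H]1CO[C@@H]2c1cc(OC)c(O)c(OC)c1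
F4 | step 14 | [4-(bromomethyl)-2-methoxyphenoxy]triisopropylsilane | COc1cc(CBr)ccc1O[Si](C(C)C)(C(C)C)C(C)C
F5 | step 15 | methyl 2-(5-{(1R,2S,5R,6S)-6-[3,5-dimethoxy-4-(triisopropylsilyloxy)phenyl]-3,7-dioxabicyclo[3.3.0]octan-2-yl}-3-methoxy-2-{[3-methoxy-4-(triisopropylsilyloxy)phenyl]methoxy}phenyl)acetate | COc1cc(cc(CC(=O)OC)c1OCc1ccc(O[Si](C(C)C)(C(C)C)C(C)C)c(OC)c1)[C@H]1OC[C@H]2[C@@H]1CO[C@@H]2c1cc(OC)c(O[Si](C(C)C)(C(C)C)C(C)C)c(OC)c1
F6 | step 16 | (1R,2S,5R)-menthyl 2-diazo-2-(5-{(1R,2S,5R,6S)-6-[3,5-dimethoxy-4-(triisopropylsilyloxy)phenyl]-3,7-dioxabicyclo[3.3.0]octan-2-yl}-3-methoxy-2-{[3-methoxy-4-(triisopropylsilyloxy)phenyl]methoxy}phenyl)acetate | COc1cc(cc(C(=[N+]=[N-])C(=O)O[C@@H]2C[C@H](C)CC[C@H]2C(C)C)c1OCc1ccc(O[Si](C(C)C)(C(C)C)C(C)C)c(OC)c1)[C@H]1OC[C@H]2[C@@H]1CO[C@@H]2c1cc(OC)c(O[Si](C(C)C)(C(C)C)C(C)C)c(OC)c1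
F7 | step 16 | (1R,2S,5R)-menthyl (2S,3R)-7-methoxy-2-[3-methoxy-4-(triisopropylsilyloxy)phenyl]-5-{(1R,2S,5R,6S)-6-[3,5-dimethoxy-4-(triisopropylsilyloxy)phenyl]-3,7-dioxabicyclo[3.3.0]octan-2-yl}-2,3-dihydro-1-benzofuran-3-carboxylate | COc1cc([C@H]2Oc3c(OC)cc([C@H]4OC[C@H]5[C@@H]4CO[C@@H]5c4cc(OC)c(O[Si](C(C)C)(C(C)C)C(C)C)c(OC)c4)cc3[C@H]2C(=O)O[C@@H]2C[C@H](C)CC[C@H]2C(C)C)ccc1O[Si](C(C)C)(C(C)C)C(C)C
A1 | alternative 1 | (+)-medioresinol, (1R,2S,5R,6S)-2-(4-hydroxy-3-methoxyphenyl)-6-(4-hydroxy-3,5-dimethoxyphenyl)-3,7-dioxabicyclo[3.3.0]octane | COc1cc(ccc1O)[C@H]1OC[C@H]2[C@@H]1CO[C@@H]2c1cc(OC)c(O)c(OC)c1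
A2 | alternative 1 | (2R,3R)-2-(4-hydroxy-3-methoxybenzyl)-3-(4-hydroxy-3,5-dimethoxybenzyl)butane-1,4-diol | COc1cc(C[C@@H](CO)[C@H](CO)Cc2cc(OC)c(O)c(OC)c2)ccc1O
A3 | alternative 2 | (2S,3S)-3-(tert-butyldimethylsilyloxymethyl)-7-methoxy-2-[3-methoxy-4-(tosyloxy)phenyl]-2,3-dihydro-1-benzofuran (2,3-cis) | COc1cc([C@H]2Oc3c(OC)cccc3[C@H]2CO[Si](C)(C)C(C)(C)C)ccc1OS(=O)(=O)c1ccc(C)cc1
A4 | alternative 2 | (1R,2S)-3-(tert-butyldimethylsilyloxy)-2-(2-hydroxy-3-methoxyphenyl)-1-[3-methoxy-4-(tosyloxy)phenyl]propan-1-ol (syn) | COc1cc([C@H](O)[C@H](CO[Si](C)(C)C(C)(C)C)c2cccc(OC)c2O)ccc1OS(=O)(=O)c1ccc(C)cc1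
A5 | alternative 3 | (1S,2S,5R,6S)-2-(4-allyloxy-3-methoxyphenyl)-6-[4-(tert-butyldimethylsilyloxy)-3,5-dimethoxyphenyl]-8-methoxy-3,7-dioxabicyclo[3.3.0]octane | C=CCOc1ccc(cc1OC)[C@H]1OC[C@H]2[C@@H]1[C@H](OC)O[C@@H]2c1cc(OC)c(O[Si](C)(C)C(C)(C)C)c(OC)c1
A6 | alternative 3 | {(2S,3R)-2-[4-(tert-butyldimethylsilyloxy)-3,5-dimethoxyphenyl]-2,3-dihydrofuran-3-yl}methanol | OC[C@H]1C=CO[C@@H]1c1cc(OC)c(O[Si](C)(C)C(C)(C)C)c(OC)c1
A7 | alternative 3 | 4-allyloxy-3-methoxybenzaldehyde dimethyl acetal | C=CCOc1ccc(cc1OC)C(OC)OC
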